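**Plan**
- **Cuts:** O7–H is masked as O7–Si. The C2–C3 bond of ring C is then cut and C2 is re-tied to the C4 oxygen, which turns the chroman-4-one into a 4-methylidene-4H-1,3-benzodioxine. Behind that lie C4=CH2 (lactone methylenation), the aryl–prenyl bonds at C6 and C8 (coupling of a diiodide) and the two C2–O acetal bonds (salicylic acid plus veratraldehyde).
- **Enabling feature:** C2 bears O1 and the 3,4-dimethoxyphenyl ring B, and both stabilise a cation at C2. C3–C4 is the enol unit of an aryl ketone sitting on ring A ortho to O1, so cation and enol are held on one benzene ring and can collapse to C2–C3.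
- **Forward order:** rings A and B are bought. The 1,3-dioxin-4-one ring is closed on diiodinated ring A, O7 is silylated, both prenyl groups are coupled on, C=O becomes C=CH2, and the dioxine ring is isomerised into ring C.
- **Stereochemistry:** the acetal carbon is carried racemic and is planarised in the rearrangement, where a chiral counter-anion sets (2S). The last step is buffered so that ring C cannot open.

Key step: step 6

Assumption: the sense of induction of the chiral anion cannot be derived for this new substrate class. It is to be established on a first run. Stannane 8 is a purchased reagent.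

Step 1
Reactants: 1 2,4-dihydroxybenzoic acid
Product: 2 2,4-dihydroxy-3,5-diiodobenzoic acid
Conditions: ICl (2.05 equiv), AcOH, 20 → 40 °C; H2O, aq Na2S2O3
Reagents that add atoms: iodine monochloride, ClI
Why: Electrophilic aromatic iodination, in which both hydroxyl groups direct to C3 and C5 (the only free ortho/para positions) and exact stoichiometry at mild temperature should stop the reaction before ipso-iododecarboxylation at C1.

Step 2
Reactants: 2 2,4-dihydroxy-3,5-diiodobenzoic acid; 3 3,4-dimethoxybenzaldehyde (veratraldehyde)
Product: 6 rac-2-(3,4-dimethoxyphenyl)-7-hydroxy-6,8-diiodo-4H-1,3-benzodioxin-4-one, via tris(trimethylsilyl) derivative 4 (not isolated), via 7-O-trimethylsilyl benzodioxinone 5 (not isolated)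
Conditions: (Me3Si)2NH (2.5 equiv), cat. TMSCl, THF, 60 °C, volatiles removed in the same flask; 3 (1.1 equiv), TMSOTf (15 mol %), CH2Cl2, −78 → −30 °C; pyridine, then pH 7 buffer/THF, rt
Reagents that add atoms: hexamethyldisilazane, C[Si](C)(C)N[Si](C)(C)C (its Me3Si groups are carried by 4 and 5 only; none remains in 6)
Why: Noyori-type silyl-transfer acetalisation, as used for the dioxanone stage of the Petasis–Ferrier union, in which TMSOTf activates the aldehyde, the silyl ester and the ortho silyl ether add in turn with loss of hexamethyldisiloxane, only the 2-O/CO2 pair can close a six-membered ring, and the Me3Si group on the acidic 7-phenol falls off in the neutral work-up; C2 forms racemic, which is harmless.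

Step 3
Reactants: 6 rac-2-(3,4-dimethoxyphenyl)-7-hydroxy-6,8-diiodo-4H-1,3-benzodioxin-4-one
Product: 7 rac-7-(tert-butyldimethylsilyloxy)-2-(3,4-dimethoxyphenyl)-6,8-diiodo-4H-1,3-benzodioxin-4-one
Conditions: TBSCl (1.3 equiv), imidazole (2.5 equiv), CH2Cl2, 0 °C → rt
Reagents that add atoms: tert-butyldimethylsilyl chloride, CC(C)(C)[Si](C)(C)Cl
Why: Standard imidazole-mediated phenol silylation, which removes the acidic proton that would protonate the allylstannane of step 4 and consume the titanium reagent of step 5, under conditions too mild to open the acylal.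

Step 4
Reactants: 7 rac-7-(tert-butyldimethylsilyloxy)-2-(3,4-dimethoxyphenyl)-6,8-diiodo-4H-1,3-benzodioxin-4-one; 8 tributyl(3-methylbut-2-en-1-yl)stannane (2.6 equiv)
Product: 9 rac-7-(tert-butyldimethylsilyloxy)-2-(3,4-dimethoxyphenyl)-6,8-bis(3-methylbut-2-en-1-yl)-4H-1,3-benzodioxin-4-one
Conditions: Pd2(dba)3 (5 mol %), P(2-furyl)3 (20 mol %), 1,4-dioxane, 80 °C, degassed
Reagents that add atoms: none
Why: Twofold Stille coupling, in which aryl iodides add readily to Pd(0), the allyl-type stannane transmetalates fast and reductive elimination at the unsubstituted allyl terminus gives the linear prenyl group; the neutral, fluoride-free medium spares acylal and silyl ether, and allylation of benzodioxinone electrophiles with allylstannanes is routine.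

Step 5
Reactants: 9 rac-7-(tert-butyldimethylsilyloxy)-2-(3,4-dimethoxyphenyl)-6,8-bis(3-methylbut-2-en-1-yl)-4H-1,3-benzodioxin-4-one
Product: 10 rac-7-(tert-butyldimethylsilyloxy)-2-(3,4-dimethoxyphenyl)-4-methylidene-6,8-bis(3-methylbut-2-en-1-yl)-4H-1,3-benzodioxine
Conditions: Cp2TiMe2 (2.5 equiv), toluene, 70 °C, dark; hexane, filtration through basic alumina (1 % Et3N)
Reagents that add atoms: dimethyltitanocene (Petasis reagent), C[Ti+2]C.c1cc[cH-]c1.c1cc[cH-]c1
Why: Petasis olefination, in which thermally formed Cp2Ti=CH2 adds [2+2] to the lactone carbonyl and cycloreverts under the drive of the Ti=O bond; the reagent is neither acidic nor basic, leaves trisubstituted alkenes, the aryl silyl ether and the acetal alone, and is the standard way from 1,3-dioxan-4-ones to their enol acetals.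

Step 6
Reactants: 10 rac-7-(tert-butyldimethylsilyloxy)-2-(3,4-dimethoxyphenyl)-4-methylidene-6,8-bis(3-methylbut-2-en-1-yl)-4H-1,3-benzodioxine
Product: 12 (2S)-7-(tert-butyldimethylsilyloxy)-2-(3,4-dimethoxyphenyl)-6,8-bis(3-methylbut-2-en-1-yl)-2,3-dihydro-4H-chromen-4-one, via silyl enol ether oxocarbenium ion 11 (not isolated)
Conditions: IDPi (5 mol %, the enantiomer that gives (2S)-12; BINOL-derived imidodiphosphorimidate, N-triflyl core, 3,3'-aryl wings) pre-silylated with methallyl-SiMe3 (5 mol %), toluene, −78 °C; Et3N quench at −78 °C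
Reagents that add atoms: none
Why: Proposed new method: the silylium Lewis acid binds the enol-ether oxygen O3, the C2–O3 bond ionises, and either enantiomer of 10 gives the same planar cation 11 (O1=C2 oxocarbenium, stabilised by O1 and by ring B) that carries an ortho silyl enol ether and is paired with the chiral anion; rotation about C4–C4a brings the former methylidene carbon (C3) onto C2, an intramolecular Mukaiyama-type addition forms C2–C3, and the silyl group moves from the new ketone to the next molecule of 10. The closest known reaction types are the Me2AlCl-promoted Petasis–Ferrier rearrangement of 4-methylidene-1,3-dioxanes to tetrahydropyran-4-ones, the chiral-Brønsted-acid aza-Petasis–Ferrier rearrangement, and counter-anion-directed additions of silyl enol ethers to oxocarbenium ions; new are the benzo-fused aryloxy acetal and enantiocontrol of the all-oxygen rearrangement. Ring C closes in the 6-(enolendo)-endo-trig mode, the C3=C4 enol bond and the O1=C2 bond both lying inside the forming ring, as in the parent rearrangement. C2, the only new stereocentre, is set by the confined anion, which covers one face of the cation, so the reaction is stereoconvergent and the configuration of racemic 10 is irrelevant. Three selectivities are needed: C2–O3 over C2–O1 cleavage (the latter is reversible and leads nowhere, whereas C–C bond formation is irreversible), the enol carbon over the C8 prenyl alkene as nucleophile (the silyl enol ether is by far the stronger π-donor, which should suppress Prins-type closure), and no crossover (both partners sit ortho on ring A). The low temperature, the absence of protic acid and the cold amine quench should protect the prenyl groups and the silyl ether and hold back opening of ring C, which would racemise C2.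

Step 7
Reactants: 12 (2S)-7-(tert-butyldimethylsilyloxy)-2-(3,4-dimethoxyphenyl)-6,8-bis(3-methylbut-2-en-1-yl)-2,3-dihydro-4H-chromen-4-one
Product: 13 (2S)-2-(3,4-dimethoxyphenyl)-7-hydroxy-6,8-bis(3-methylbut-2-en-1-yl)-2,3-dihydro-4H-chromen-4-one (IN0946)
Conditions: TBAF/AcOH (1:1, 1.2 equiv), THF, 0 °C
Reagents that add atoms: none
Why: Fluoride cleavage of an aryl silyl ether, buffered with acetic acid so that no free base can open ring C by E1cB (retro-oxa-Michael) and racemise C2, and with no acid strong enough to cyclise the ortho-prenylphenol to a chroman.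

**Compound list**
1 | 2,4-dihydroxybenzoic acid | O=C(O)c1ccc(O)cc1O | starting material
2 | 2,4-dihydroxy-3,5-diiodobenzoic acid | O=C(O)c1cc(I)c(O)c(I)c1O | intermediate
3 | 3,4-dimethoxybenzaldehyde (veratraldehyde) | COc1ccc(C=O)cc1OC | starting material
4 | trimethylsilyl 3,5-diiodo-2,4-bis(trimethylsilyloxy)benzoate | C[Si](C)(C)OC(=O)c1cc(I)c(O[Si](C)(C)C)c(I)c1O[Si](C)(C)C | intermediate
5 | rac-2-(3,4-dimethoxyphenyl)-6,8-diiodo-7-(trimethylsilyloxy)-4H-1,3-benzodioxin-4-one | COc1ccc(C2OC(=O)c3cc(I)c(O[Si](C)(C)C)c(I)c3O2)cc1OC | intermediate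
6 | rac-2-(3,4-dimethoxyphenyl)-7-hydroxy-6,8-diiodo-4H-1,3-benzodioxin-4-one | COc1ccc(C2OC(=O)c3cc(I)c(O)c(I)c3O2)cc1OC | intermediate
7 | rac-7-(tert-butyldimethylsilyloxy)-2-(3,4-dimethoxyphenyl)-6,8-diiodo-4H-1,3-benzodioxin-4-one | COc1ccc(C2OC(=O)c3cc(I)c(O[Si](C)(C)C(C)(C)C)c(I)c3O2)cc1OC | intermediate
8 | tributyl(3-methylbut-2-en-1-yl)stannane | CCCC[Sn](CCCC)(CCCC)CC=C(C)C | starting material
9 | rac-7-(tert-butyldimethylsilyloxy)-2-(3,4-dimethoxyphenyl)-6,8-bis(3-methylbut-2-en-1-yl)-4H-1,3-benzodioxin-4-one | COc1ccc(C2OC(=O)c3cc(CC=C(C)C)c(O[Si](C)(C)C(C)(C)C)c(CC=C(C)C)c3O2)cc1OC | intermediate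
10 | rac-7-(tert-butyldimethylsilyloxy)-2-(3,4-dimethoxyphenyl)-4-methylidene-6,8-bis(3-methylbut-2-en-1-yl)-4H-1,3-benzodioxine | COc1ccc(C2OC(=C)c3cc(CC=C(C)C)c(O[Si](C)(C)C(C)(C)C)c(CC=C(C)C)c3O2)cc1OC | intermediate
11 | ring-opened aryloxy(3,4-dimethoxyphenyl)methylium (oxocarbenium) ion bearing the ortho 1-(trimethylsilyloxy)vinyl group, paired with the catalyst anion; Me3Si comes from the catalyst | COc1ccc(C=[O+]c2c(CC=C(C)C)c(O[Si](C)(C)C(C)(C)C)c(CC=C(C)C)cc2C(=C)O[Si](C)(C)C)cc1OC | intermediate
12 | (2S)-7-(tert-butyldimethylsilyloxy)-2-(3,4-dimethoxyphenyl)-6,8-bis(3-methylbut-2-en-1-yl)-2,3-dihydro-4H-chromen-4-one | COc1ccc([C@@H]2CC(=O)c3cc(CC=C(C)C)c(O[Si](C)(C)C(C)(C)C)c(CC=C(C)C)c3O2)cc1OC | intermediate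
13 | (2S)-2-(3,4-dimethoxyphenyl)-7-hydroxy-6,8-bis(3-methylbut-2-en-1-yl)-2,3-dihydro-4H-chromen-4-one (IN0946) | COc1ccc([C@@H]2CC(=O)c3cc(CC=C(C)C)c(O)c(CC=C(C)C)c3O2)cc1OC | target

Total step count: 7. Longest linear sequence: 7 steps (1 → 13).

**Steps most likely to fail**

**Step 6 (new method).**
- Facial discrimination may be poor, because the cation is strongly stabilised and bulky and may pair only loosely with the anion.
- The C8 prenyl alkene may capture the cation.
- Lewis-acid-induced reversible opening of ring C may erode the enantiomeric purity after the event.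

The fallback uses known chemistry, sets out from 10 and rejoins the route at 12. Mild hydrolysis of the enol acetal (PPTS, wet THF, 0 °C) would release 1-[4-(tert-butyldimethylsilyloxy)-2-hydroxy-3,5-bis(3-methylbut-2-en-1-yl)phenyl]ethanone F1. Condensation with DMF dimethyl acetal (toluene, 90 °C) would give (E)-1-[4-(tert-butyldimethylsilyloxy)-2-hydroxy-3,5-bis(3-methylbut-2-en-1-yl)phenyl]-3-(dimethylamino)prop-2-en-1-one F2. Warm acetic acid would close this to 7-(tert-butyldimethylsilyloxy)-6,8-bis(3-methylbut-2-en-1-yl)-4H-chromen-4-one F3. A rhodium/chiral-diene-catalysed asymmetric 1,4-addition of 3,4-dimethoxyphenylboronic acid to this chromone, an established entry to enantioenriched flavanones, would then deliver 12. The ligand enantiomer is chosen for (2S).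

**Step 4.**
- Transfer of the bulky prenyl group to the doubly ortho-substituted C8 position may be sluggish.
- Hydrodeiodination may then compete.
- Coupling through the γ-terminus may also compete.
- Slow loss of the silyl group at the reaction temperature is possible.

The fallback sets out from 7 and rejoins the route at 9. A twofold Stille coupling with the smaller and regiochemically unambiguous allyltributylstannane (same catalyst, 60 °C) would give rac-7-(tert-butyldimethylsilyloxy)-2-(3,4-dimethoxyphenyl)-6,8-di(prop-2-en-1-yl)-4H-1,3-benzodioxin-4-one F4. Olefin cross-metathesis with excess 2-methylbut-2-ene (Grubbs second-generation catalyst, CH2Cl2, 40 °C) would convert both allyl groups into prenyl groups.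

**Step 2.**
- Ring closure by the hindered, electron-poor aryl silyl ether may stay incomplete.
- The acylal of an electron-rich aldehyde may hydrolyse during work-up.

The fallback sets out from 3 and 2 and rejoins the route at 6. Veratraldehyde would first be converted with acetic anhydride (cat. FeCl3, rt) into (3,4-dimethoxyphenyl)methanediyl diacetate F5. This geminal diacetate would then be exchanged with acid 2 under thermodynamic control (cat. H2SO4, toluene, 60 °C, reduced pressure to strip acetic acid). That is the classical acylal-exchange route to 2-substituted benzodioxinones.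

**Further compounds**
F1 | step 6 | 1-[4-(tert-butyldimethylsilyloxy)-2-hydroxy-3,5-bis(3-methylbut-2-en-1-yl)phenyl]ethanone | CC(=O)c1cc(CC=C(C)C)c(O[Si](C)(C)C(C)(C)C)c(CC=C(C)C)c1O
F2 | step 6 | (E)-1-[4-(tert-butyldimethylsilyloxy)-2-hydroxy-3,5-bis(3-methylbut-2-en-1-yl)phenyl]-3-(dimethylamino)prop-2-en-1-one | CN(C)/C=C/C(=O)c1cc(CC=C(C)C)c(O[Si](C)(C)C(C)(C)C)c(CC=C(C)C)c1O
F3 | step 6 | 7-(tert-butyldimethylsilyloxy)-6,8-bis(3-methylbut-2-en-1-yl)-4H-chromen-4-one | O=c1ccoc2c(CC=C(C)C)c(O[Si](C)(C)C(C)(C)C)c(CC=C(C)C)cc12
F4 | step 4 | rac-7-(tert-butyldimethylsilyloxy)-2-(3,4-dimethoxyphenyl)-6,8-di(prop-2-en-1-yl)-4H-1,3-benzodioxin-4-one | COc1ccc(C2OC(=O)c3cc(CC=C)c(O[Si](C)(C)C(C)(C)C)c(CC=C)c3O2)cc1OC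
F5 | step 2 | (3,4-dimethoxyphenyl)methanediyl diacetate | COc1ccc(C(OC(C)=O)OC(C)=O)cc1OC
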